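The readings were generated by integration on assumed constants.

I started from the constants the earlier runs allow.

| flask | substrate | coupling partner | capture agent | remark | time |
|---|---|---|---|---|---|
| oak | 0.16 M | 0.36 M | 2.4 mM | run made earlier |  |
| maple | 0.28 M | 0.36 M | 2.4 mM | run made earlier |  |
| elm | 0.12 M | 0.36 M | 1.9 mM | run made earlier |  |
| dawn | 0.20 M | 0.360 M | 1.20 mM |  | 2.0 min |
| autumn | 0.12 M | 0.360 M | 2.40 mM |  | 2.0 min |

| run | time / s | target / % | substrate / % |
|---|---|---|---|
| oak | 10.0 | 3.5 | 63.2 |
| oak | 12.0 | 4.3 | 56.8 |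
| oak | 25.0 | 11.2 | 35.3 |
| oak | 40.0 | 14.4 | 20.7 |
| oak | 50.0 | 16.1 | 16.6 |
| oak | 60.0 | 18.2 | 12.1 |
| oak | 80.0 | 19.3 | 6.8 |
| maple | 12.0 | 3.5 | 60.2 |
| maple | 25.0 | 8.3 | 40.4 |
| maple | 40.0 | 14.3 | 28.4 |
| maple | 50.0 | 15.4 | 22.1 |
| maple | 60.0 | 18.1 | 20.2 |
| maple | 80.0 | 15.9 | 13.9 |
| elm | 10.0 | 3.7 | 61.6 |
| elm | 20.0 | 9.4 | 41.5 |
| elm | 40.0 | 16.2 | 20.0 |
| elm | 60.0 | 18.2 | 8.5 |
| elm | 80.0 | 19.2 | 3.4 |

(each reading ± 1 percentage point)



- which one finishes higher in amount of target, in percent of the substrate charged ("neither" within 2 percentage points) (dawn / autumn / neither)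
- amount of target at the end, in percent of the substrate charged, dawn
- amount of target at the end, in percent of the substrate charged, autumn

I assumed that each substrate takes one coupling partner, so that substrate, the limiting reagent, falls as κab, where a and b are the fractions left of the two charges. Then ln(b/a) grows in a straight line with time, with slope κx, where x is the partner's excess, the part of its charge beyond the substrate's. Taking the reading at the same time, 40.0 s, in each run, oak gave 3.08 min⁻¹, maple 3.00 min⁻¹ and elm 2.92 min⁻¹, each figure resting on one reading and carrying its scatter, so I took the mean, 3.00 min⁻¹, as κ, the coupling constant at a partner charge of 0.360 M.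

With E = exp(−κxt) and r the substrate's charge as a share of the partner's, a = xE/(1 − rE). This left 3.21% in dawn and 1.23% in autumn. Oak and elm read about 20.3% of consumed substrate as target, so I computed the correction alone: a gap of 0.4 percentage points, smaller than the margin of 2 points, which means neither.

The forecast said autumn, with 16% for dawn and 20.5% for autumn, reading the slowing as “a poison formed in proportion to substrate consumed”.

The flasks gave neither: dawn 17.0%, autumn 17.1%.

    open intermediate + capture agent → trapped intermediate (k = 0.160 M⁻¹ s⁻¹)
    substrate + coupling partner → open intermediate + by-product (k = 0.140 M⁻¹ s⁻¹)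
    crystals ⇌ by-product, rate k3*(cs3 - [by-product]) while solid is left; crystals form when [by-product] > cs3 (solubility = 39.0 mM, k = 0.330 s⁻¹)
    open intermediate ⇌ target (K = 0.410, k = 0.0180 s⁻¹)
    open intermediate ⇌ isomer of the product (K = 13.0, k = 0.00840 s⁻¹)

Substrate left stood at 3.14% in dawn and 1.19% in autumn, while autumn's target went from 18.6% after 1.00 min to 17.1% after 2.00 min as the isomer of the product grew from 21.6% to 42.5%. The share of consumed substrate held as target at the end was therefore 17.3%, and with κ's substrate figures this gives a gap of 0.34 points.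

Take autumn with 0.14 M of coupling partner. Scaling κ to that charge leaves 26.5% of the substrate and, at that share, 12.7% target; the computed flask gave 26.3% and 13.2%.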